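**Direct plan and its weak points**

A direct plan would start from 2,4,6-trihydroxybenzophenone A1 and attach the two prenyl groups to the finished ring one after the other, each by O-tert-prenylation under zerovalent-palladium catalysis and thermal Claisen rearrangement. This would give the 3-prenyl compound A2 and then the 3,5-diprenyl compound A3, and a twofold O-methylation would close the route.
- The first C-prenylation of the free acylphloroglucinol would be weak: three hydroxyls compete, O- and C-attack compete, the catalysis has no precedent on such a substrate, and an ortho-prenyl phenol closes easily to a chroman.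
- The second prenylation would repeat the same unproven sequence on a more hindered, more electron-rich substrate, so every shortfall multiplies.
- The closing dimethylation would have to stop at two of three hydroxyls on a fully substituted phloroglucinol. Over-methylation and dearomatising C-methylation threaten, and the OH/OMe pattern rests on a late selectivity.

**Retrosynthetic overview**

Ring A (C1 benzoyl, C2 OH, C3 prenyl, C4 OMe, C5 prenyl, C6 OMe) alternates oxygen and carbon substituents, the mark of a benzoyl-primed tetraketide, so ring A is built last and is not decorated.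
Key disconnections are C5–C6 (conjugate addition–elimination) and C1–C2 (Claisen condensation). They split ring A into a four-carbon β-methoxy enoate (C2–C5, with both prenyl groups and the C4 methyl ether) and a two-carbon benzoylketene dimethyl acetal (C6–C1, with the benzoyl group and the C6 methyl ether).
The enoate would come from methyl acetoacetate by two enolate prenylations in one flask and O-methylation, the acetal from benzoyl chloride and 1,1-dimethoxyethene. Only ring A is closed; the phenyl ring is bought.
No aromatic ring is prenylated and no phenol is methylated selectively: the OH/OMe pattern follows from which carbonyls are masked (C4, C6) and which carbon is the ester (C2).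

Key step: step 4

Remark: prenyl means 3-methylbut-2-en-1-yl; the target has no stereocentre, and 1,1-dimethoxyethene is taken as a purchasable reagent.

**Route**

Step 1
Reactants: 1 methyl acetoacetate; 2 prenyl bromide (1-bromo-3-methylbut-2-ene)
Product: 4 methyl 7-methyl-2-(3-methylbut-2-en-1-yl)-3-oxooct-6-enoate, via methyl 7-methyl-3-oxooct-6-enoate 3 (not isolated)
Conditions: NaH (1.1 equiv), THF, 0 °C; n-BuLi (1.05 equiv), 0 °C; 2 (1.0 equiv), 0 °C; then 2 (1.1 equiv), DMPU, rt to 45 °C
Reagents that add atoms: 1-bromo-3-methylbut-2-ene, CC(C)=CCBr
Why: β-Keto ester dianion alkylation: the γ-carbanion is by far the more nucleophilic site and should take the first prenyl group by SN2, and the remaining stabilised α-enolate of 3 should be C-alkylated by the second equivalent on warming, the primary allylic bromide reacting without allylic transposition.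

Step 2
Reactants: 4 methyl 7-methyl-2-(3-methylbut-2-en-1-yl)-3-oxooct-6-enoate; 5 dimethyl sulfate
Product: 6 methyl (2E)-3-methoxy-7-methyl-2-(3-methylbut-2-en-1-yl)octa-2,6-dienoate
Conditions: Me2SO4 (1.2 equiv), K2CO3 (2 equiv), DMSO, rt
Reagents that add atoms: dimethyl sulfate, COS(=O)(=O)OC
Why: O-alkylation of an ambident β-keto ester enolate: the free potassium enolate in DMSO should react with the hard electrophile at oxygen, C-methylation being further disfavoured because it would create a quaternary carbon; the (E)-isomer is expected to prevail, and the geometry is erased in step 4.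

Step 3
Reactants: 7 benzoyl chloride; 8 1,1-dimethoxyethene
Product: 9 3,3-dimethoxy-1-phenylprop-2-en-1-one
Conditions: 8 (1.5 equiv), Et3N (1.5 equiv), Et2O, 0 °C to rt; filtration, distillation, storage under argon
Reagents that add atoms: benzoyl chloride, O=C(Cl)c1ccccc1
Why: C-acylation of a ketene acetal by an acyl chloride: the nucleophilic β-carbon of 8 should attack benzoyl chloride and Et3N should remove the proton of the oxocarbenium ion, giving the push–pull acylketene acetal, which is stabilised by conjugation.

Step 4
Reactants: 6 methyl (2E)-3-methoxy-7-methyl-2-(3-methylbut-2-en-1-yl)octa-2,6-dienoate; 9 3,3-dimethoxy-1-phenylprop-2-en-1-one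
Product: 11 [2-hydroxy-4,6-dimethoxy-3,5-bis(3-methylbut-2-en-1-yl)phenyl](phenyl)methanone, via masked tetraketide ester 10 (not isolated)
Conditions: LiN(i-Pr)2 (LDA, 1.1 equiv), THF, −78 °C; 9 (1.1 equiv), −78 to 0 °C; KOt-Bu (1.5 equiv), 0 to 40 °C; cold aq. HCl (0.5 M)
Reagents that add atoms: 3,3-dimethoxy-1-phenylprop-2-en-1-one, COC(OC)=CC(=O)c1ccccc1
Why: Proposed new method: LDA should remove a γ-hydrogen of 6 (at future C5) to give the lithium dienolate, whose γ-carbon adds to the acetal carbon of 9 and expels methoxide (C5–C6 bond), giving the masked benzoyl tetraketide 10 in which C4–O and C6–O are already methyl enol ethers; the base then removes the doubly vinylogous C5–H, and the α-carbon of the resulting phenyl-ketone enolate (C1) attacks the ester carbonyl (C2) in a 6-(enolexo)-exo-trig Claisen condensation, the only ring closure of the step, after which loss of methoxide and enolisation give the phenoxide of 11. The closest known reaction types are the Staunton–Weinreb annulation (lateral carbanion of an ortho-toluate, Michael addition to a β-methoxy enone, Claisen closure onto the ester, aromatisation) and the base-mediated Claisen folding of 3,5,7-triketo esters to acylphloroglucinols; neither has been shown for an acyclic γ-deprotonated β-methoxy enoate with an acylketene O,O-acetal. The step needs γ- over α-attack of the dienolate, 1,4- over 1,2-addition to 9, and Claisen over aldol folding: the α-carbon (C3) carries a prenyl group, so its adduct would hold two adjacent fully substituted carbons and should revert; the carbonyl group of 9 is a doubly donor-substituted vinylogous carbonate whose 1,2-adducts should also revert; and the aldol mode (C3 onto the benzoyl carbonyl) can only give a non-aromatisable tertiary alkoxide that reopens, whereas the Claisen mode is made irreversible by loss of methoxide and formation of the chelated phenoxide. The double-bond geometries of 6 and 10 should not matter, because every C–C bond of the chain belongs to a delocalised anion and can rotate before closure; no stereocentre is formed. The OH/OMe pattern is fixed by construction, since only the ester carbon (C2) emerges as a free hydroxyl, hydrogen-bonded to the benzoyl group.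

**Compound list**

1 | methyl acetoacetate (methyl 3-oxobutanoate) | COC(=O)CC(C)=O | starting material
2 | prenyl bromide (1-bromo-3-methylbut-2-ene) | CC(C)=CCBr | starting material
3 | methyl 7-methyl-3-oxooct-6-enoate (formed as its enolate) | COC(=O)CC(=O)CCC=C(C)C | intermediate
4 | methyl 7-methyl-2-(3-methylbut-2-en-1-yl)-3-oxooct-6-enoate (racemic, labile α-centre) | COC(=O)C(CC=C(C)C)C(=O)CCC=C(C)C | intermediate
5 | dimethyl sulfate | COS(=O)(=O)OC | starting material
6 | methyl (2E)-3-methoxy-7-methyl-2-(3-methylbut-2-en-1-yl)octa-2,6-dienoate | COC(=O)/C(CC=C(C)C)=C(/OC)CCC=C(C)C | intermediate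
7 | benzoyl chloride | O=C(Cl)c1ccccc1 | starting material
8 | 1,1-dimethoxyethene | C=C(OC)OC | starting material
9 | 3,3-dimethoxy-1-phenylprop-2-en-1-one | COC(OC)=CC(=O)c1ccccc1 | intermediate
10 | methyl 3,5-dimethoxy-2,4-bis(3-methylbut-2-en-1-yl)-7-oxo-7-phenylhepta-2,5-dienoate (racemic at C4, mixture of double-bond isomers) | COC(=O)C(CC=C(C)C)=C(OC)C(CC=C(C)C)C(OC)=CC(=O)c1ccccc1 | intermediate
11 | [2-hydroxy-4,6-dimethoxy-3,5-bis(3-methylbut-2-en-1-yl)phenyl](phenyl)methanone | COc1c(CC=C(C)C)c(O)c(C(=O)c2ccccc2)c(OC)c1CC=C(C)C | target

**Step count and risks**

Total step count: 4. Longest linear sequence: 3 steps (steps 1, 2 and 4); step 3 makes the second fragment.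

Steps most likely to fail:

1. Step 4 (Proposed new method). The dienolate may attack through its α-carbon or add to the carbonyl group of 9, or the open-chain intermediate may fail to close. The fallback sets out from 6 and comes back at 11, using a pyranone relay of known reaction types. The γ-lithio dienolate of 6 (LDA, THF, −78 °C) would be acetylated at the γ-carbon with N-acetylimidazole and would lactonise to 4-methoxy-6-methyl-3,5-bis(3-methylbut-2-en-1-yl)-2H-pyran-2-one F1. Lateral lithiation of the 6-methyl group (LDA) and acylation with methyl benzoate would give 4-methoxy-3,5-bis(3-methylbut-2-en-1-yl)-6-(2-oxo-2-phenylethyl)-2H-pyran-2-one F2. Mg(OMe)2 in MeOH at reflux would open the lactone to the methyl ester and close ring A by Claisen condensation to [2,6-dihydroxy-4-methoxy-3,5-bis(3-methylbut-2-en-1-yl)phenyl](phenyl)methanone F3. One of its two equivalent chelated hydroxyls would then be methylated with 5 (1.05 equiv, K2CO3, acetone) to give 11.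

2. Step 2. Methylation at the α-carbon may compete with O-methylation of the ambident enolate and give a quaternary ketone that cannot enter the annulation. The fallback sets out from 4 and comes back at 6 without an enolate. Trimethyl orthoformate with catalytic TsOH in MeOH at rt would give the ketal methyl 3,3-dimethoxy-7-methyl-2-(3-methylbut-2-en-1-yl)oct-6-enoate F4. Loss of methanol on warming in toluene with a trace of acid would then give 6, conjugation with the ester steering the elimination towards C2.

3. Step 3. The hydrogen chloride released may cleave the ketene acetal, and the moisture-sensitive acylketene acetal may hydrolyse to the β-keto ester. The fallback sets out from 7 and comes back at 9 by vinylic substitution. Friedel–Crafts acylation of 1,1-dichloroethene with 7 (AlCl3, CH2Cl2) and loss of HCl would give 3,3-dichloro-1-phenylprop-2-en-1-one F5. Twofold addition–elimination with NaOMe (2.1 equiv, MeOH, 0 °C) would then give 9.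

**Further compounds**

F1 | step 4 | 4-methoxy-6-methyl-3,5-bis(3-methylbut-2-en-1-yl)-2H-pyran-2-one | COC1=C(CC=C(C)C)C(=O)OC(C)=C1CC=C(C)C
F2 | step 4 | 4-methoxy-3,5-bis(3-methylbut-2-en-1-yl)-6-(2-oxo-2-phenylethyl)-2H-pyran-2-one | COC1=C(CC=C(C)C)C(=O)OC(CC(=O)c2ccccc2)=C1CC=C(C)C
F3 | step 4 | [2,6-dihydroxy-4-methoxy-3,5-bis(3-methylbut-2-en-1-yl)phenyl](phenyl)methanone | COc1c(CC=C(C)C)c(O)c(C(=O)c2ccccc2)c(O)c1CC=C(C)C
F4 | step 2 | methyl 3,3-dimethoxy-7-methyl-2-(3-methylbut-2-en-1-yl)oct-6-enoate | COC(=O)C(CC=C(C)C)C(OC)(OC)CCC=C(C)C
F5 | step 3 | 3,3-dichloro-1-phenylprop-2-en-1-one | O=C(C=C(Cl)Cl)c1ccccc1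
A1 | direct plan | (phenyl)(2,4,6-trihydroxyphenyl)methanone | O=C(c1ccccc1)c1c(O)cc(O)cc1O
A2 | direct plan | [2,4,6-trihydroxy-3-(3-methylbut-2-en-1-yl)phenyl](phenyl)methanone | CC(C)=CCc1c(O)cc(O)c(C(=O)c2ccccc2)c1O
A3 | direct plan | [2,4,6-trihydroxy-3,5-bis(3-methylbut-2-en-1-yl)phenyl](phenyl)methanone | CC(C)=CCc1c(O)c(CC=C(C)C)c(O)c(C(=O)c2ccccc2)c1O
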